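**Strategy.** The route rests on cutting the bond between C3 of the chromanone ring and C1′ of the B ring. At the chromone oxidation level C3 is the α-carbon of the C2=C3–C4=O enone and can carry iodine, so a one-pot Negishi coupling joins a 3-iodochromone with the arylzinc reagent made from the prenylated B-ring bromide and delivers the whole isoflavone skeleton. The C2=C3 bond is then a latent, regiodefined enolate: conjugate reduction and reagent-controlled enolate hydroxylation set the (S)-carbinol at C3. A prenyl ether protects O5 throughout and is moved to C8 at the end by a Claisen–Cope rearrangement.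

Key step: step 5

Remark: C3 of the target is (S) (CIP order OH > C4 > C2 > C1′); the name sophonorol F is kept as given.
Remark: the (−)-antipode of the oxaziridine in step 7 is assigned to the (S)-product by analogy with ring-locked tetrasubstituted sodium enolates of 2-alkyl-1-tetralones and 3-benzylchroman-4-ones; this assignment is not secured for a 3-aryl substrate, and if a pilot run shows the opposite sense the (+)-antipode is used in its place.

**Step 1**
Reactants: 1 2′,6′-dihydroxy-4′-methoxyacetophenone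
Product: 2 1-[2-hydroxy-4-methoxy-6-(3-methylbut-2-enyloxy)phenyl]ethan-1-one
Conditions: prenyl bromide (1.05 equiv), K2CO3, acetone, reflux
Reagents that add atoms: prenyl bromide (1-bromo-3-methylbut-2-ene), CC(C)=CCBr
Why: Williamson etherification; the two hydroxyls of 1 are equivalent, and once one is alkylated the other is held in a strong hydrogen bond to the acetyl oxygen, so the reaction should stop at the mono-ether.

**Step 2**
Reactants: 2 1-[2-hydroxy-4-methoxy-6-(3-methylbut-2-enyloxy)phenyl]ethan-1-one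
Product: 4 3-iodo-7-methoxy-5-(3-methylbut-2-enyloxy)-4H-chromen-4-one, via enaminone 3 (not isolated)
Conditions: DMF-DMA, 90 °C; concentrate; I2, CHCl3, rt
Reagents that add atoms: N,N-dimethylformamide dimethyl acetal, COC(OC)N(C)C; iodine, II
Why: Enaminone condensation followed by iodine-induced cyclisation to the 3-iodochromone; iodine attacks the strongly nucleophilic enaminone α-carbon, the free ortho-hydroxyl adds to the iminium carbon and dimethylamine is lost, while the prenyl ether alkene has no neighbouring nucleophile for iodoetherification.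

**Step 3**
Reactants: 5 4-bromo-3-methoxyphenol
Product: 6 1-bromo-2-methoxy-4-(methoxymethoxy)benzene
Conditions: NaH, MOMCl, THF–DMF, 0 °C → rt
Reagents that add atoms: chloromethyl methyl ether, COCCl
Why: O-alkylation of the phenoxide (Williamson type); the MOM group directs the metalation of step 4 and tolerates the organolithium, hydride and amide reagents that follow.

**Step 4**
Reactants: 6 1-bromo-2-methoxy-4-(methoxymethoxy)benzene
Product: 8 1-bromo-2-methoxy-4-(methoxymethoxy)-3-(3-methylbut-2-enyl)benzene, via aryllithium 7 (not isolated)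
Conditions: LiTMP (from TMPH and n-BuLi), THF, −78 °C; then CuBr·SMe2 (10 mol%), prenyl bromide, −78 → 0 °C
Reagents that add atoms: prenyl bromide (1-bromo-3-methylbut-2-ene), CC(C)=CCBr
Why: Directed ortho-metalation followed by copper-catalysed SN2 allylation; the proton between OMe and OMOM is the most acidic and doubly coordinated site, it is meta to bromine so that an amide base should cause neither halogen–metal exchange nor aryne formation, and the arylcopper species attacks prenyl bromide at its primary carbon.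

**Step 5**
Reactants: 8 1-bromo-2-methoxy-4-(methoxymethoxy)-3-(3-methylbut-2-enyl)benzene; 4 3-iodo-7-methoxy-5-(3-methylbut-2-enyloxy)-4H-chromen-4-one
Product: 11 7-methoxy-3-[2-methoxy-4-(methoxymethoxy)-3-(3-methylbut-2-enyl)phenyl]-5-(3-methylbut-2-enyloxy)-4H-chromen-4-one, via aryllithium 9 (not isolated), via arylzinc chloride 10 (not isolated)
Conditions: n-BuLi, THF, −78 °C; ZnCl2, −78 °C → rt; then 4, Pd2(dba)3 (2 mol%), SPhos (8 mol%), THF, rt → 40 °C
Reagents that add atoms: none
Why: Bromine–lithium exchange on 8 and transmetalation to zinc give arylzinc 10 with the metal exactly at C1′, because the bromine was placed ortho to the methoxy group; Pd(0) inserts into the C3–I bond of 4, an α-iodoenone that should undergo oxidative addition at room temperature, and transmetalation followed by reductive elimination forges the C3–C1′ bond. The closest known reaction type is the Negishi coupling, and Pd-catalysed arylation of 3-iodochromones is the standard entry to isoflavones. No ring is closed and no stereocentre is formed; C3 stays sp2 so that the C2=C3 bond can later deliver a regiodefined enolate. The step needs chemoselectivity for C–I over the allylic aryl ether at O5 and over addition to the chromone carbonyl or C2: arylzinc chlorides do not add to enones without copper, and insertion into the vinylic C–I bond should outrun ionisation of the hindered prenyl ether when the coupling is run near room temperature with a biarylphosphine ligand. The single ortho-methoxy group on the zinc reagent is within the scope of SPhos-type catalysts.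

**Step 6**
Reactants: 11 7-methoxy-3-[2-methoxy-4-(methoxymethoxy)-3-(3-methylbut-2-enyl)phenyl]-5-(3-methylbut-2-enyloxy)-4H-chromen-4-one
Product: 13 (±)-7-methoxy-3-[2-methoxy-4-(methoxymethoxy)-3-(3-methylbut-2-enyl)phenyl]-5-(3-methylbut-2-enyloxy)chroman-4-one, via lithium enolate 12 (not isolated)
Conditions: L-Selectride (1.1 equiv), THF, −78 °C; aq NH4Cl
Reagents that add atoms: none
Why: Conjugate (1,4) hydride reduction of the chromone enone by the bulky trialkylborohydride, which attacks the unsubstituted C2 and keeps the carbonyl masked as its enolate until protonation; the C3 stereocentre is formed as a racemate on purpose, since it is erased in step 7.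

**Step 7**
Reactants: 13 (±)-7-methoxy-3-[2-methoxy-4-(methoxymethoxy)-3-(3-methylbut-2-enyl)phenyl]-5-(3-methylbut-2-enyloxy)chroman-4-one
Product: 15 (3S)-3-hydroxy-7-methoxy-3-[2-methoxy-4-(methoxymethoxy)-3-(3-methylbut-2-enyl)phenyl]-5-(3-methylbut-2-enyloxy)chroman-4-one, via sodium enolate 14 (not isolated)
Conditions: NaHMDS, THF, −78 °C; (−)-[(8,8-dimethoxycamphoryl)sulfonyl]oxaziridine, −78 °C; aq NH4Cl at −78 °C
Reagents that add atoms: (−)-(2S,8aS)-[(8,8-dimethoxycamphoryl)sulfonyl]oxaziridine, CC1(C)[C@H]2CC[C@@]13CS(=O)(=O)N4O[C@]34C2(OC)OC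
Why: Davis asymmetric enolate oxidation; C3 is the only enolisable position, and the enantiopure N-sulfonyloxaziridine should transfer oxygen to one face of the ring-locked tetrasubstituted sodium enolate in an open SN2-type transition state (reagent control), the dimethoxy reagent being the variant suited to enolates with an alkoxy group peri to the carbonyl, so that the (S)-carbinol is expected.

**Step 8**
Reactants: 15 (3S)-3-hydroxy-7-methoxy-3-[2-methoxy-4-(methoxymethoxy)-3-(3-methylbut-2-enyl)phenyl]-5-(3-methylbut-2-enyloxy)chroman-4-one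
Product: 17 (3S)-3,5-dihydroxy-7-methoxy-3-[2-methoxy-4-(methoxymethoxy)-3-(3-methylbut-2-enyl)phenyl]-8-(3-methylbut-2-enyl)chroman-4-one, via ortho-dienone 16 (not isolated)
Conditions: Eu(fod)3 (10 mol%), NaHCO3, PhCl, 85 °C
Reagents that add atoms: none
Why: Europium(III)-catalysed para-Claisen–Cope rearrangement; a [3,3] shift of the O5 prenyl ether to the ortho carbon C6 gives a dienone that, activated by chelation of the 4,5-dioxygen unit, should undergo a second [3,3] (Cope) shift to C8 and then enolise, which restores the linear prenyl group, frees the C5 hydroxyl and leaves the quaternary C3 stereocentre untouched.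

**Step 9**
Reactants: 17 (3S)-3,5-dihydroxy-7-methoxy-3-[2-methoxy-4-(methoxymethoxy)-3-(3-methylbut-2-enyl)phenyl]-8-(3-methylbut-2-enyl)chroman-4-one
Product: 18 sophonorol F, (3S)-3,5-dihydroxy-3-[4-hydroxy-2-methoxy-3-(3-methylbut-2-enyl)phenyl]-7-methoxy-8-(3-methylbut-2-enyl)chroman-4-one
Conditions: HCl (1.25 M in MeOH), MeOH–CH2Cl2, 0 °C → rt
Reagents that add atoms: none
Why: Acid-catalysed acetal cleavage by transacetalisation to methanol; mild anhydrous HCl at or below room temperature is the usual way to unmask MOM-protected phenols next to prenyl groups, and it should not ionise the tertiary C3–OH, which lies α to a carbonyl.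

**Compound list**
1 | 1-(2,6-dihydroxy-4-methoxyphenyl)ethan-1-one (2′,6′-dihydroxy-4′-methoxyacetophenone) | CC(=O)c1c(O)cc(OC)cc1O | starting material
2 | 1-[2-hydroxy-4-methoxy-6-(3-methylbut-2-enyloxy)phenyl]ethan-1-one | CC(=O)c1c(O)cc(OC)cc1OCC=C(C)C | intermediate
3 | (E)-3-(dimethylamino)-1-[2-hydroxy-4-methoxy-6-(3-methylbut-2-enyloxy)phenyl]prop-2-en-1-one (enaminone, not isolated) | CN(C)/C=C/C(=O)c1c(O)cc(OC)cc1OCC=C(C)C | intermediate
4 | 3-iodo-7-methoxy-5-(3-methylbut-2-enyloxy)-4H-chromen-4-one | COc1cc(OCC=C(C)C)c2c(c1)occ(I)c2=O | intermediate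
5 | 4-bromo-3-methoxyphenol | COc1cc(O)ccc1Br | starting material
6 | 1-bromo-2-methoxy-4-(methoxymethoxy)benzene | COCOc1ccc(Br)c(OC)c1 | intermediate
7 | [3-bromo-2-methoxy-6-(methoxymethoxy)phenyl]lithium (not isolated) | COCOc1ccc(Br)c(OC)c1[Li] | intermediate
8 | 1-bromo-2-methoxy-4-(methoxymethoxy)-3-(3-methylbut-2-enyl)benzene | COCOc1ccc(Br)c(OC)c1CC=C(C)C | intermediate
9 | [2-methoxy-4-(methoxymethoxy)-3-(3-methylbut-2-enyl)phenyl]lithium (not isolated) | COCOc1ccc([Li])c(OC)c1CC=C(C)C | intermediate
10 | chloro[2-methoxy-4-(methoxymethoxy)-3-(3-methylbut-2-enyl)phenyl]zinc (not isolated) | COCOc1ccc([Zn]Cl)c(OC)c1CC=C(C)C | intermediate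
11 | 7-methoxy-3-[2-methoxy-4-(methoxymethoxy)-3-(3-methylbut-2-enyl)phenyl]-5-(3-methylbut-2-enyloxy)-4H-chromen-4-one | COc1cc(OCC=C(C)C)c2c(c1)occ(-c1ccc(OCOC)c(CC=C(C)C)c1OC)c2=O | intermediate
12 | lithium 7-methoxy-3-[2-methoxy-4-(methoxymethoxy)-3-(3-methylbut-2-enyl)phenyl]-5-(3-methylbut-2-enyloxy)-2H-chromen-4-olate (not isolated) | COc1cc(OCC=C(C)C)c2c(c1)OCC(c1ccc(OCOC)c(CC=C(C)C)c1OC)=C2O[Li] | intermediate
13 | (±)-7-methoxy-3-[2-methoxy-4-(methoxymethoxy)-3-(3-methylbut-2-enyl)phenyl]-5-(3-methylbut-2-enyloxy)chroman-4-one (racemic at C3) | COc1cc(OCC=C(C)C)c2c(c1)OCC(c1ccc(OCOC)c(CC=C(C)C)c1OC)C2=O | intermediate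
14 | sodium 7-methoxy-3-[2-methoxy-4-(methoxymethoxy)-3-(3-methylbut-2-enyl)phenyl]-5-(3-methylbut-2-enyloxy)-2H-chromen-4-olate (not isolated) | COc1cc(OCC=C(C)C)c2c(c1)OCC(c1ccc(OCOC)c(CC=C(C)C)c1OC)=C2O[Na] | intermediate
15 | (3S)-3-hydroxy-7-methoxy-3-[2-methoxy-4-(methoxymethoxy)-3-(3-methylbut-2-enyl)phenyl]-5-(3-methylbut-2-enyloxy)chroman-4-one | COc1cc(OCC=C(C)C)c2c(c1)OC[C@@](O)(c1ccc(OCOC)c(CC=C(C)C)c1OC)C2=O | intermediate
16 | (3S)-3-hydroxy-7-methoxy-3-[2-methoxy-4-(methoxymethoxy)-3-(3-methylbut-2-enyl)phenyl]-6-(2-methylbut-3-en-2-yl)-2,3-dihydro-4H-chromene-4,5(6H)-dione (ortho-dienone, C6 epimers, not isolated) | C=CC(C)(C)C1C(=O)C2=C(C=C1OC)OC[C@@](O)(c1ccc(OCOC)c(CC=C(C)C)c1OC)C2=O | intermediate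
17 | (3S)-3,5-dihydroxy-7-methoxy-3-[2-methoxy-4-(methoxymethoxy)-3-(3-methylbut-2-enyl)phenyl]-8-(3-methylbut-2-enyl)chroman-4-one | COc1cc(O)c2c(c1CC=C(C)C)OC[C@@](O)(c1ccc(OCOC)c(CC=C(C)C)c1OC)C2=O | intermediate
18 | sophonorol F, (3S)-3,5-dihydroxy-3-[4-hydroxy-2-methoxy-3-(3-methylbut-2-enyl)phenyl]-7-methoxy-8-(3-methylbut-2-enyl)chroman-4-one | COc1cc(O)c2c(c1CC=C(C)C)OC[C@@](O)(c1ccc(O)c(CC=C(C)C)c1OC)C2=O | target

**Step count.** Total: 9 steps. Longest linear sequence: 7 steps (steps 1, 2, 5, 6, 7, 8, 9 from 1; equally steps 3, 4, 5, 6, 7, 8, 9 from 5).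

**Steps most likely to fail**

Step 7. What may go wrong: insufficient or reversed facial discrimination when oxygen is transferred to a 3-aryl-substituted enolate, or capture of the enolate by the sulfonimine by-product. The fallback replaces the stoichiometric chiral oxidant by catalyst control with dioxygen under phase-transfer conditions. It sets out from 13: a cinchona-derived quaternary ammonium salt (cinchonidinium or its pseudoenantiomeric cinchoninium, chosen for the sense required), 50% aq KOH/toluene, O2 (1 atm), P(OEt)3, 0 °C. The chiral ammonium enolate should take up dioxygen on one face to give (3S)-3-hydroperoxy-7-methoxy-3-[2-methoxy-4-(methoxymethoxy)-3-(3-methylbut-2-enyl)phenyl]-5-(3-methylbut-2-enyloxy)chroman-4-one F1, which triethyl phosphite reduces in the same flask. The sequence comes back to the route at 15.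

Step 8. What may go wrong: enolisation of the ortho-dienone before the Cope shift, which would leave the 6-(1,1-dimethylallyl) isomer, or thermal and Lewis-acid degradation of the tertiary α-ketol. The fallback runs the rearrangement one stage earlier on the flat, robust chromone nucleus and protects O5 afterwards. It sets out from 11: Eu(fod)3, NaHCO3, PhCl, 85 °C should lead via the isoflavone ortho-dienone F2 to the 5-hydroxy-8-prenylisoflavone F3. NaH and MOMCl in DMF then give the bis-MOM isoflavone F4. L-Selectride reduces it via the lithium enolate F5 to the racemic bis-MOM isoflavanone F6. NaHMDS and the oxaziridine of step 7 give, via the sodium enolate F7, the (S)-configured bis-MOM carbinol F8. HCl in MeOH removes both MOM groups, and the sequence comes back at 18, one step longer.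

Step 5. What may go wrong: loss of the arylzinc reagent by proton transfer or homocoupling, and sluggish transmetalation of the ortho-substituted, electron-rich aryl group. The fallback is a Suzuki–Miyaura coupling with an isolated, purified boron reagent. It sets out from aryllithium 9, which is quenched with 2-isopropoxy-4,4,5,5-tetramethyl-1,3,2-dioxaborolane to give the aryl pinacol boronic ester F9. This is coupled with 4 (Pd(dppf)Cl2, K3PO4, dioxane–H2O, 60 °C) and comes back to the route at 11, at the cost of one more isolation.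

**Further compounds**
F1 | step 7 | (3S)-3-hydroperoxy-7-methoxy-3-[2-methoxy-4-(methoxymethoxy)-3-(3-methylbut-2-enyl)phenyl]-5-(3-methylbut-2-enyloxy)chroman-4-one | COc1cc(OCC=C(C)C)c2c(c1)OC[C@@](OO)(c1ccc(OCOC)c(CC=C(C)C)c1OC)C2=O
F2 | step 8 | 7-methoxy-3-[2-methoxy-4-(methoxymethoxy)-3-(3-methylbut-2-enyl)phenyl]-6-(2-methylbut-3-en-2-yl)-4H-chromene-4,5(6H)-dione (isoflavone ortho-dienone) | C=CC(C)(C)C1C(=O)C2=C(C=C1OC)OC=C(c1ccc(OCOC)c(CC=C(C)C)c1OC)C2=O
F3 | step 8 | 5-hydroxy-7-methoxy-3-[2-methoxy-4-(methoxymethoxy)-3-(3-methylbut-2-enyl)phenyl]-8-(3-methylbut-2-enyl)-4H-chromen-4-one | COc1cc(O)c2c(c1CC=C(C)C)occ(-c1ccc(OCOC)c(CC=C(C)C)c1OC)c2=O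
F4 | step 8 | 7-methoxy-5-(methoxymethoxy)-3-[2-methoxy-4-(methoxymethoxy)-3-(3-methylbut-2-enyl)phenyl]-8-(3-methylbut-2-enyl)-4H-chromen-4-one | COc1cc(OCOC)c2c(c1CC=C(C)C)occ(-c1ccc(OCOC)c(CC=C(C)C)c1OC)c2=O
F5 | step 8 | lithium 7-methoxy-5-(methoxymethoxy)-3-[2-methoxy-4-(methoxymethoxy)-3-(3-methylbut-2-enyl)phenyl]-8-(3-methylbut-2-enyl)-2H-chromen-4-olate | COc1cc(OCOC)c2c(c1CC=C(C)C)OCC(c1ccc(OCOC)c(CC=C(C)C)c1OC)=C2O[Li]
F6 | step 8 | (±)-7-methoxy-5-(methoxymethoxy)-3-[2-methoxy-4-(methoxymethoxy)-3-(3-methylbut-2-enyl)phenyl]-8-(3-methylbut-2-enyl)chroman-4-one | COc1cc(OCOC)c2c(c1CC=C(C)C)OCC(c1ccc(OCOC)c(CC=C(C)C)c1OC)C2=O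
F7 | step 8 | sodium 7-methoxy-5-(methoxymethoxy)-3-[2-methoxy-4-(methoxymethoxy)-3-(3-methylbut-2-enyl)phenyl]-8-(3-methylbut-2-enyl)-2H-chromen-4-olate | COc1cc(OCOC)c2c(c1CC=C(C)C)OCC(c1ccc(OCOC)c(CC=C(C)C)c1OC)=C2O[Na]
F8 | step 8 | (3S)-3-hydroxy-7-methoxy-5-(methoxymethoxy)-3-[2-methoxy-4-(methoxymethoxy)-3-(3-methylbut-2-enyl)phenyl]-8-(3-methylbut-2-enyl)chroman-4-one | COc1cc(OCOC)c2c(c1CC=C(C)C)OC[C@@](O)(c1ccc(OCOC)c(CC=C(C)C)c1OC)C2=O
F9 | step 5 | 2-[2-methoxy-4-(methoxymethoxy)-3-(3-methylbut-2-enyl)phenyl]-4,4,5,5-tetramethyl-1,3,2-dioxaborolane | COCOc1ccc(B2OC(C)(C)C(C)(C)O2)c(OC)c1CC=C(C)C
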